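**Retrosynthetic overview**
- Feature: ring E (the central phenol ring) is bonded through C3' to C3 of unit 1 (5-hydroxy-7-methoxychromone: benzo ring A, pyranone ring C, 2-aryl ring B) and through C1' to C2 of unit 2 (5,7-dihydroxychromone: benzo ring D, pyranone ring F). It therefore sits on the enolate carbon of one pyranone and on the acyl carbon of the other.
- Key disconnection: O1-C2 and C2-C3 of ring C and of ring F are cut together. This leads back to one bis(aryl ester) that holds a deoxybenzoin CH2 (future C3 of unit 1) and an acetyl CH3 (future C3 of unit 2).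
- The bis(aryl ester) comes from a ring A/ring E deoxybenzoin acid by two carbodiimide esterifications. A MOM group on the ring A phenol fixes their order: ring E ester first, ring B ester second.
- The CH2-C3' bond of the deoxybenzoin is made by palladium-catalysed alpha-arylation of a protected ring A acetophenone with a ring E aryl bromide.
- Ring order: all five benzene rings are bought, rings C and F are closed together in the key step, and global hydrogenolysis ends the route.

Key step: step 10

Remark: the SMILES carries no stereodescriptor. The target has no stereocentre and the C3-C3' biaryl axis is taken as configurationally unassigned, so nothing stereochemical has to be controlled.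

**Step 1**
Reactants: 1 1-(2,6-dihydroxy-4-methoxyphenyl)ethanone
Product: 2 1-[2-(benzyloxy)-6-hydroxy-4-methoxyphenyl]ethanone
Conditions: BnBr (1.05 equiv), K2CO3 (1.1 equiv), acetone, reflux
Reagents that add atoms: benzyl bromide, BrCc1ccccc1
Why: Williamson etherification of one of two equivalent hydroxyls should stop at the monoether, because the remaining hydroxyl is then locked in a strong hydrogen bond to the acetyl carbonyl.

**Step 2**
Reactants: 2 1-[2-(benzyloxy)-6-hydroxy-4-methoxyphenyl]ethanone
Product: 3 1-[2-(benzyloxy)-4-methoxy-6-(methoxymethoxy)phenyl]ethanone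
Conditions: NaH (1.1 equiv), DMF, 0 °C; then MOMCl (1.2 equiv), 0 °C to rt
Reagents that add atoms: chloromethyl methyl ether, COCCl
Why: Irreversible deprotonation breaks the chelate and the sodium phenoxide is O-alkylated (Williamson-type acetal protection), which masks the ring A phenol through the palladium step and the first esterification.

**Step 3**
Reactants: 4 methyl 3-bromo-4-hydroxybenzoate
Product: 5 methyl 4-(benzyloxy)-3-bromobenzoate
Conditions: BnBr (1.1 equiv), K2CO3 (1.5 equiv), DMF, rt
Reagents that add atoms: benzyl bromide, BrCc1ccccc1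
Why: Williamson etherification of an acidic phenol (para ester, ortho bromine) puts on the ring E oxygen the benzyl group that later keeps this oxygen out of the ring closures.

**Step 4**
Reactants: 3 1-[2-(benzyloxy)-4-methoxy-6-(methoxymethoxy)phenyl]ethanone (1.2 equiv); 5 methyl 4-(benzyloxy)-3-bromobenzoate
Product: 6 methyl 4-(benzyloxy)-3-{2-[2-(benzyloxy)-4-methoxy-6-(methoxymethoxy)phenyl]-2-oxoethyl}benzoate
Conditions: Pd2(dba)3 (2 mol %), Xantphos (5 mol %), K3PO4 (2.5 equiv), toluene, 90 °C, Ar
Reagents that add atoms: none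
Why: In this Buchwald-Hartwig-Miura alpha-arylation of a methyl ketone, zerovalent palladium inserts into the C-Br bond, the potassium enolate binds and reductive elimination forms CH2-C3', while the weak base K3PO4 spares the methyl ester and the wide-bite-angle ligand together with the ortho benzyloxy group should hold the reaction at monoarylation.

**Step 5**
Reactants: 6 methyl 4-(benzyloxy)-3-{2-[2-(benzyloxy)-4-methoxy-6-(methoxymethoxy)phenyl]-2-oxoethyl}benzoate
Product: 7 4-(benzyloxy)-3-{2-[2-(benzyloxy)-4-methoxy-6-(methoxymethoxy)phenyl]-2-oxoethyl}benzoic acid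
Conditions: LiOH·H2O (3 equiv), THF/MeOH/H2O, 40 °C, Ar; then 1 M HCl to pH 4, 0 °C
Reagents that add atoms: lithium hydroxide, [Li+].[OH-]
Why: Saponification by acyl-oxygen cleavage touches only the methyl ester, since the MOM acetal and the benzyl ethers are stable to base and the brief cold acidification should leave the acetal in place.

**Step 6**
Reactants: 8 1-(2,4,6-trihydroxyphenyl)ethanone
Product: 9 1-[2,4-bis(benzyloxy)-6-hydroxyphenyl]ethanone
Conditions: BnBr (2.1 equiv), K2CO3 (2.2 equiv), DMF, rt
Reagents that add atoms: benzyl bromide, BrCc1ccccc1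
Why: Williamson etherification takes the para hydroxyl and one ortho hydroxyl, while the last ortho hydroxyl stays chelated to the acetyl carbonyl and remains free as the ester-forming phenol of ring D.

**Step 7**
Reactants: 7 4-(benzyloxy)-3-{2-[2-(benzyloxy)-4-methoxy-6-(methoxymethoxy)phenyl]-2-oxoethyl}benzoic acid; 9 1-[2,4-bis(benzyloxy)-6-hydroxyphenyl]ethanone
Product: 10 2-acetyl-3,5-bis(benzyloxy)phenyl 4-(benzyloxy)-3-{2-[2-(benzyloxy)-4-methoxy-6-(methoxymethoxy)phenyl]-2-oxoethyl}benzoate
Conditions: EDC·HCl (1.5 equiv), DMAP (0.3 equiv), CH2Cl2, rt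
Reagents that add atoms: none
Why: Steglich esterification through the acylpyridinium ion acylates the only free phenol present, because the similarly chelated ring A phenol is still masked as its MOM ether and self-condensation is excluded.

**Step 8**
Reactants: 10 2-acetyl-3,5-bis(benzyloxy)phenyl 4-(benzyloxy)-3-{2-[2-(benzyloxy)-4-methoxy-6-(methoxymethoxy)phenyl]-2-oxoethyl}benzoate
Product: 11 2-acetyl-3,5-bis(benzyloxy)phenyl 4-(benzyloxy)-3-{2-[2-(benzyloxy)-6-hydroxy-4-methoxyphenyl]-2-oxoethyl}benzoate
Conditions: 2 M aq HCl, THF/iPrOH, 45 °C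
Reagents that add atoms: none
Why: Acid-catalysed acetal hydrolysis removes the MOM group, which is activated by the neighbouring ketone, under conditions in which aryl benzoates and aryl benzyl ethers hydrolyse only very slowly.

**Step 9**
Reactants: 11 2-acetyl-3,5-bis(benzyloxy)phenyl 4-(benzyloxy)-3-{2-[2-(benzyloxy)-6-hydroxy-4-methoxyphenyl]-2-oxoethyl}benzoate; 12 4-(benzyloxy)benzoic acid
Product: 13 bis(aryl ester): 2-acetyl-3,5-bis(benzyloxy)phenyl 4-(benzyloxy)-3-[2-(2-(benzyloxy)-6-{[4-(benzyloxy)benzoyl]oxy}-4-methoxyphenyl)-2-oxoethyl]benzoate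
Conditions: EDC·HCl (2 equiv), DMAP (0.5 equiv), CH2Cl2, rt
Reagents that add atoms: none
Why: A second Steglich esterification overcomes the chelated ring A phenol through the reactive acylpyridinium ion, and the near-neutral medium enolises neither ketone, so no acyl transfer should start early.

**Step 10**
Reactants: 13 bis(aryl ester)
Product: 15 pentabenzyl ether of the target, via bis(1,3-diketone) diphenol 14 (not isolated)
Conditions: KOtBu (6 equiv), THF (0.02 M), 0 °C to rt, Ar; then AcOH and p-TsOH·H2O (8 equiv) in the same flask, 65 °C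
Reagents that add atoms: none
Why: KOtBu deprotonates the ring E benzylic methylene next to the ring A ketone and the acetyl methyl on ring D, and each enolate carbon adds to the aryl ester carbonyl ortho to its own ketone through a six-membered cyclic tetrahedral intermediate that expels the phenoxide, so both aroyl groups move from O to C, both C2-C3 bonds form, and 14 is held as a stabilised polyanion that resists retro-Claisen cleavage. This is the Baker-Venkataraman rearrangement, known for 2-aroyloxyacetophenones (flavones) and for 2-aroyloxydeoxybenzoins (2,3-diarylchromones), followed by the usual acid cyclodehydration. On acidification the ring A phenol adds to the 4-benzyloxybenzoyl ketone and the ring D phenol adds to the ring E aroyl ketone, each by 6-exo-trig closure to a 2-hydroxychromanone that loses water, which forms O1-C2 in ring C and in ring F. No stereocentre is created, since the enolisable CH of 14 ends as the sp2 carbon C3 of unit 1. The step needs each enolate to take only its own ester, which is secured because the neighbouring ester is reached through a six-membered transition state whereas the remote one would require a meta-bridged or macrocyclic geometry or a bimolecular encounter that dilution disfavours. It also needs a single closure mode per diketone, which is secured because the second ortho oxygen of ring A, that of ring D and the ring E oxygen all carry benzyl, so only one phenol stands beside each diketone.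

**Step 11**
Reactants: 15 pentabenzyl ether of the target
Product: 16 target CNP0284832.0
Conditions: H2 (1 atm), 10% Pd/C, THF/MeOH, rt
Reagents that add atoms: none
Why: Catalytic hydrogenolysis cleaves the five benzylic C-O bonds, while the aryl methyl ether has no benzylic C-O bond and the conjugated, highly substituted pyranone double bonds are not reduced at atmospheric pressure.

**Compound list**
1 | 1-(2,6-dihydroxy-4-methoxyphenyl)ethanone | CC(=O)c1c(O)cc(OC)cc1O | starting material
2 | 1-[2-(benzyloxy)-6-hydroxy-4-methoxyphenyl]ethanone | CC(=O)c1c(O)cc(OC)cc1OCc1ccccc1 | intermediate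
3 | 1-[2-(benzyloxy)-4-methoxy-6-(methoxymethoxy)phenyl]ethanone | CC(=O)c1c(OCOC)cc(OC)cc1OCc1ccccc1 | intermediate
4 | methyl 3-bromo-4-hydroxybenzoate | COC(=O)c1ccc(O)c(Br)c1 | starting material
5 | methyl 4-(benzyloxy)-3-bromobenzoate | COC(=O)c1ccc(OCc2ccccc2)c(Br)c1 | intermediate
6 | methyl 4-(benzyloxy)-3-{2-[2-(benzyloxy)-4-methoxy-6-(methoxymethoxy)phenyl]-2-oxoethyl}benzoate | COC(=O)c1ccc(OCc2ccccc2)c(CC(=O)c2c(OCOC)cc(OC)cc2OCc2ccccc2)c1 | intermediate
7 | 4-(benzyloxy)-3-{2-[2-(benzyloxy)-4-methoxy-6-(methoxymethoxy)phenyl]-2-oxoethyl}benzoic acid | O=C(O)c1ccc(OCc2ccccc2)c(CC(=O)c2c(OCOC)cc(OC)cc2OCc2ccccc2)c1 | intermediate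
8 | 1-(2,4,6-trihydroxyphenyl)ethanone | CC(=O)c1c(O)cc(O)cc1O | starting material
9 | 1-[2,4-bis(benzyloxy)-6-hydroxyphenyl]ethanone | CC(=O)c1c(O)cc(OCc2ccccc2)cc1OCc1ccccc1 | intermediate
10 | MOM-protected mono(aryl ester) of the ring E deoxybenzoin acid | COCOc1cc(OC)cc(OCc2ccccc2)c1C(=O)Cc1cc(C(=O)Oc2cc(OCc3ccccc3)cc(OCc3ccccc3)c2C(C)=O)ccc1OCc1ccccc1 | intermediate
11 | mono(aryl ester) with free ring A phenol | COc1cc(O)c(C(=O)Cc2cc(C(=O)Oc3cc(OCc4ccccc4)cc(OCc4ccccc4)c3C(C)=O)ccc2OCc2ccccc2)c(OCc2ccccc2)c1 | intermediate
12 | 4-(benzyloxy)benzoic acid | O=C(O)c1ccc(OCc2ccccc2)cc1 | starting material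
13 | bis(aryl ester) of the ring E deoxybenzoin (key-step precursor) | COc1cc(OCc2ccccc2)c(C(=O)Cc2cc(C(=O)Oc3cc(OCc4ccccc4)cc(OCc4ccccc4)c3C(C)=O)ccc2OCc2ccccc2)c(OC(=O)c2ccc(OCc3ccccc3)cc2)c1 | intermediate
14 | bis(1,3-diketone) diphenol (racemic, enolisable CH; not isolated) | COc1cc(O)c(C(=O)C(C(=O)c2ccc(OCc3ccccc3)cc2)c2cc(C(=O)CC(=O)c3c(O)cc(OCc4ccccc4)cc3OCc3ccccc3)ccc2OCc2ccccc2)c(OCc2ccccc2)c1 | intermediate
15 | 5-(benzyloxy)-3-{2-(benzyloxy)-5-[5,7-bis(benzyloxy)-4-oxo-4H-chromen-2-yl]phenyl}-2-[4-(benzyloxy)phenyl]-7-methoxy-4H-chromen-4-one (pentabenzyl ether of the target) | COc1cc(OCc2ccccc2)c2c(=O)c(-c3cc(-c4cc(=O)c5c(OCc6ccccc6)cc(OCc6ccccc6)cc5o4)ccc3OCc3ccccc3)c(-c3ccc(OCc4ccccc4)cc3)oc2c1 | intermediate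
16 | 3-[5-(5,7-dihydroxy-4-oxo-4H-chromen-2-yl)-2-hydroxyphenyl]-5-hydroxy-2-(4-hydroxyphenyl)-7-methoxy-4H-chromen-4-one (CNP0284832.0) | COc1cc(O)c2c(=O)c(-c3cc(-c4cc(=O)c5c(O)cc(O)cc5o4)ccc3O)c(-c3ccc(O)cc3)oc2c1 | target

**Step count**
- Total step count: 11.
- Longest linear sequence: 9 steps (1, 2, 4, 5, 7, 8, 9, 10, 11).

**Steps most likely to fail**

**Step 10 (twofold acyl transfer and double closure).**
- The two transfers may run at unequal rates. The acetyl side would migrate quickly while the crowded deoxybenzoin side lags.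
- During that wait tert-butoxide could cleave the remaining aryl ester, or fragment the hindered 2-aryl-1,3-diketone by retro-Claisen reaction.
- The acid phase could also strip the peri benzyl ethers.
- The fallback closes the rings one at a time, with a base chosen for each C-H acid. It sets out from 10 and returns at 15.
- In compound 10 only the acetyl/ester pair can react. Treatment with KOtBu in THF gives the MOM-protected mono-diketone F1.
- p-TsOH·H2O in AcOH/THF at 60 °C then closes ring F and removes the MOM group in the same operation, giving the flavone-deoxybenzoin phenol F2.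
- Steglich esterification of F2 with 12 (EDC·HCl, DMAP, CH2Cl2) gives the mono(aryl ester) F3.
- The more acidic deoxybenzoin methylene of F3 is rearranged with K2CO3 in refluxing acetone to the 2-aryl-1,3-diketone F4.
- p-TsOH·H2O then closes ring C and gives 15.

**Step 4 (alpha-arylation).**
- Coupling between the ortho-benzyloxy arylpalladium species and the enolate of a di-ortho-substituted ketone may be slow.
- Intramolecular C-H arylation of the benzyl ether, hydrodebromination or enolate attack on the methyl ester could then take over.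
- The fallback replaces the enolate arylation by acylation of the arene. It sets out from 5 and returns at 6.
- Bromide 5 is coupled with the small nucleophile Me3SiCH2CN (ZnF2, Pd2(dba)3, Xantphos, DMF, 90 °C) to give the arylacetonitrile F5.
- Hoesch reaction of F5 with phloroglucinol (Oc1cc(O)cc(O)c1; HCl gas, ZnCl2, Et2O, 0 °C) gives the ketimine F6, which separates as its hydrochloride.
- Hot water hydrolyses F6 to the trihydroxydeoxybenzoin F7.
- Me2SO4 (1 equiv), K2CO3 and acetone methylate the unchelated para hydroxyl to give the 4-O-methyl ether F8.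
- BnBr (1 equiv), K2CO3 and acetone give the monobenzyl ether F9.
- NaH and MOMCl in DMF then give 6.

**Step 11 (global hydrogenolysis).**
- The reaction may stall when partly debenzylated, poorly soluble intermediates settle on the catalyst.
- Long exposure could slowly saturate the C2-C3 bond of unit 2.
- The fallback replaces hydrogenolysis by Lewis-acid cleavage. It sets out from 15 and returns at 16.
- The conditions are BCl3 (10 equiv) and pentamethylbenzene (15 equiv) in CH2Cl2 at -78 °C, followed by a MeOH quench.
- The benzyl cations are trapped by the arene, and the 7-methyl ether, which is not peri to a carbonyl, should survive at this temperature.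

**Further compounds**
F1 | step 10 | MOM-protected mono-diketone | COCOc1cc(OC)cc(OCc2ccccc2)c1C(=O)Cc1cc(C(=O)CC(=O)c2c(O)cc(OCc3ccccc3)cc2OCc2ccccc2)ccc1OCc1ccccc1
F2 | step 10 | flavone-deoxybenzoin phenol | COc1cc(O)c(C(=O)Cc2cc(-c3cc(=O)c4c(OCc5ccccc5)cc(OCc5ccccc5)cc4o3)ccc2OCc2ccccc2)c(OCc2ccccc2)c1
F3 | step 10 | mono(aryl ester) of the flavone-deoxybenzoin | COc1cc(OCc2ccccc2)c(C(=O)Cc2cc(-c3cc(=O)c4c(OCc5ccccc5)cc(OCc5ccccc5)cc4o3)ccc2OCc2ccccc2)c(OC(=O)c2ccc(OCc3ccccc3)cc2)c1
F4 | step 10 | 2-aryl-1,3-diketone carrying the finished unit 2 | COc1cc(O)c(C(=O)C(C(=O)c2ccc(OCc3ccccc3)cc2)c2cc(-c3cc(=O)c4c(OCc5ccccc5)cc(OCc5ccccc5)cc4o3)ccc2OCc2ccccc2)c(OCc2ccccc2)c1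
F5 | step 4 | methyl 4-(benzyloxy)-3-(cyanomethyl)benzoate | COC(=O)c1ccc(OCc2ccccc2)c(CC#N)c1
F6 | step 4 | methyl 4-(benzyloxy)-3-[2-imino-2-(2,4,6-trihydroxyphenyl)ethyl]benzoate | COC(=O)c1ccc(OCc2ccccc2)c(CC(=N)c2c(O)cc(O)cc2O)c1
F7 | step 4 | methyl 4-(benzyloxy)-3-[2-oxo-2-(2,4,6-trihydroxyphenyl)ethyl]benzoate | COC(=O)c1ccc(OCc2ccccc2)c(CC(=O)c2c(O)cc(O)cc2O)c1
F8 | step 4 | methyl 4-(benzyloxy)-3-[2-(2,6-dihydroxy-4-methoxyphenyl)-2-oxoethyl]benzoate | COC(=O)c1ccc(OCc2ccccc2)c(CC(=O)c2c(O)cc(OC)cc2O)c1
F9 | step 4 | methyl 4-(benzyloxy)-3-{2-[2-(benzyloxy)-6-hydroxy-4-methoxyphenyl]-2-oxoethyl}benzoate | COC(=O)c1ccc(OCc2ccccc2)c(CC(=O)c2c(O)cc(OC)cc2OCc2ccccc2)c1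
F0 | step 11 | none | none
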